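**Strategy.** The hexasubstituted A ring (C4a, C5, C6, C7, C8, C8a) is not bought but built last, onto a preformed 2-aryl-4-pyranone (the C ring). Its four contiguous oxygens map onto dimethyl squarate: the enol ether carbons become C6/C7, the carbonyl carbons C5/C8. Heating a 4-hydroxy-4-(4-oxopyran-3-yl)cyclobutenone opens the four-membered ring to a dienylketene, which closes by 6π electrocyclisation onto the pyranone C=C bond (new bond C8–C8a) and aromatises to the 5,8-dihydroxy-6,7-dimethoxyflavone; methylation in the same flask completes the pattern. The precursor is the adduct of dimethyl squarate and a 5-magnesiated 2-(4-benzyloxyphenyl)-4-pyranone.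

Key step: step 5

Remark: the target has no stereocentre and no stereogenic double bond, so it is achiral and no enantiomer has to be chosen. The stereocentres of intermediates 3, 4, 5, 9 and 11 are formed racemic and are all destroyed later in the route.

**Step 1**
Reactants: 1 trans-1-methoxy-3-(trimethylsilyloxy)buta-1,3-diene (Danishefsky's diene); 2 4-(benzyloxy)benzaldehyde
Product: 4 rac-2-[4-(benzyloxy)phenyl]-2,3-dihydro-4H-pyran-4-one, via silyl enol ether cycloadduct 3 (not isolated)
Conditions: ZnCl2 (10 mol%), THF, rt; then TFA, wet CH2Cl2, 0 °C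
Reagents that add atoms: none
Why: Lewis-acid-catalysed hetero-Diels–Alder cyclocondensation of the siloxydiene with the aldehyde C=O (diene CH2 terminus to the carbonyl carbon), followed by acid-mediated loss of methanol and of the silyl group, is the standard entry to 2-aryl-2,3-dihydro-4H-pyran-4-ones, and the C2 stereocentre is left racemic because step 3 removes it.

**Step 2**
Reactants: 4 rac-2-[4-(benzyloxy)phenyl]-2,3-dihydro-4H-pyran-4-one
Product: 5 rac-2-[4-(benzyloxy)phenyl]-5-iodo-2,3-dihydro-4H-pyran-4-one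
Conditions: I2, pyridine/CH2Cl2 (1:1), 0 °C to rt
Reagents that add atoms: iodine, II
Why: α-Iodination of a cyclic enone with iodine and pyridine should take place at C5, the only nucleophilic alkene carbon of the vinylogous ester, which puts the halogen unambiguously on the pyranone side remote from the aryl group before the second ring double bond exists.

**Step 3**
Reactants: 5 rac-2-[4-(benzyloxy)phenyl]-5-iodo-2,3-dihydro-4H-pyran-4-one
Product: 6 2-[4-(benzyloxy)phenyl]-5-iodo-4H-pyran-4-one
Conditions: DDQ (1.5 equiv), 1,4-dioxane, 90 °C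
Reagents that add atoms: none
Why: DDQ dehydrogenation of the kind used to convert flavanones into flavones should work because hydride loss from C2 is assisted by the ring oxygen and the 4-alkoxyphenyl group and loss of a C3 proton then gives the cross-conjugated 4-pyranone, while the vinyl iodide is inert to the oxidant.

**Step 4**
Reactants: 6 2-[4-(benzyloxy)phenyl]-5-iodo-4H-pyran-4-one; 7 dimethyl squarate (3,4-dimethoxycyclobut-3-ene-1,2-dione)
Product: 9 rac-4-{6-[4-(benzyloxy)phenyl]-4-oxo-4H-pyran-3-yl}-4-hydroxy-2,3-dimethoxycyclobut-2-en-1-one, via pyranonylmagnesium chloride 8 (not isolated)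
Conditions: iPrMgCl·LiCl (1.1 equiv), THF, –78 to –40 °C; then cannulation into 7 (1.5 equiv), THF, –78 °C; sat. aq. NH4Cl, –78 °C
Reagents that add atoms: none
Why: Iodine–magnesium exchange with the turbo-Grignard reagent is fast at an sp2 C–I bond next to a vinylogous ester carbonyl, 6 has no enolisable hydrogen and a poorly electrophilic pyranone carbonyl, and the alkenyl Grignard reagent should add 1,2 to one of the two equivalent ketone carbonyls of the squarate (inverse addition to an excess prevents a second addition, low temperature suppresses ring opening of 8 by β-elimination), giving a racemic carbinol centre that is lost in step 5.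

**Step 5**
Reactants: 9 rac-4-{6-[4-(benzyloxy)phenyl]-4-oxo-4H-pyran-3-yl}-4-hydroxy-2,3-dimethoxycyclobut-2-en-1-one
Product: 13 2-[4-(benzyloxy)phenyl]-5,6,7,8-tetramethoxy-4H-chromen-4-one, via dienylketene 10 (not isolated), via bicyclic dienone 11 (not isolated), via hydroquinone 12 (not isolated)
Conditions: degassed PhMe, 110 °C, Ar; then K2CO3, Me2SO4, acetone, reflux, Ar
Reagents that add atoms: dimethyl sulfate, COS(=O)(=O)OC
Why: Heating 9 should trigger conrotatory 4π electrocyclic opening of the cyclobutenone C1–C4 bond, in which the donor hydroxyl at C4 rotates outward (torquoselectivity) so that the pyranonyl group lies cis to the ketene in 10. The ketene carbon then closes onto the O–CH= carbon of the pyranone (C6 of 6) by a thermal disrotatory 6π electrocyclisation, forming the six-membered carbocycle through the C8–C8a bond (flavone numbering) to give dienone 11, whose 8a-hydrogen shifts to oxygen to give the aromatic hydroquinone 12. The closest known reaction type is the squarate-based thermal ring expansion of 4-aryl- and 4-alkenyl-4-hydroxycyclobutenones to hydroquinones and quinones (Moore-type rearrangement). No stereocentre survives, since the carbinol centre of 9 and C8a of 11 are both lost on aromatisation. The regiochemistry is fixed by the substrate: of the two neighbours of the pyranone attachment carbon only the O–CH= carbon can take part in a 6π closure (the other is the carbonyl carbon), and the squarate carbons map onto C5 (carbinol), C6 and C7 (enol ether) and C8 (ketene). The air-sensitive hydroquinone is not isolated but methylated twice under argon with dimethyl sulfate and potassium carbonate, the hydrogen-bonded 5-OH being the slower of the two.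

**Step 6**
Reactants: 13 2-[4-(benzyloxy)phenyl]-5,6,7,8-tetramethoxy-4H-chromen-4-one
Product: 14 4'-hydroxy-5,6,7,8-tetramethoxyflavone
Conditions: H2 (1 atm), 10% Pd/C, EtOAc/MeOH, rt
Reagents that add atoms: none
Why: Hydrogenolysis of the benzyl aryl ether over palladium on carbon should free the 4'-phenol while the C2=C3 bond of the aromatic pyranone and the four aryl methyl ethers stay untouched, and it avoids Lewis acids that would cleave the 5-methoxy group.

**Compound list**

1 | trans-1-methoxy-3-(trimethylsilyloxy)buta-1,3-diene (Danishefsky's diene) | CO/C=C/C(=C)O[Si](C)(C)C | starting material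
2 | 4-(benzyloxy)benzaldehyde | O=Cc1ccc(OCc2ccccc2)cc1 | starting material
3 | 2-[4-(benzyloxy)phenyl]-6-methoxy-4-(trimethylsilyloxy)-3,6-dihydro-2H-pyran (racemic, diastereomer mixture) | COC1C=C(O[Si](C)(C)C)CC(c2ccc(OCc3ccccc3)cc2)O1 | intermediate
4 | rac-2-[4-(benzyloxy)phenyl]-2,3-dihydro-4H-pyran-4-one | O=C1C=COC(c2ccc(OCc3ccccc3)cc2)C1 | intermediate
5 | rac-2-[4-(benzyloxy)phenyl]-5-iodo-2,3-dihydro-4H-pyran-4-one | O=C1CC(c2ccc(OCc3ccccc3)cc2)OC=C1I | intermediate
6 | 2-[4-(benzyloxy)phenyl]-5-iodo-4H-pyran-4-one | O=c1cc(-c2ccc(OCc3ccccc3)cc2)occ1I | intermediate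
7 | dimethyl squarate (3,4-dimethoxycyclobut-3-ene-1,2-dione) | COC1=C(OC)C(=O)C1=O | starting material
8 | {6-[4-(benzyloxy)phenyl]-4-oxo-4H-pyran-3-yl}magnesium chloride (LiCl complex) | O=c1cc(-c2ccc(OCc3ccccc3)cc2)occ1[Mg]Cl | intermediate
9 | rac-4-{6-[4-(benzyloxy)phenyl]-4-oxo-4H-pyran-3-yl}-4-hydroxy-2,3-dimethoxycyclobut-2-en-1-one | COC1=C(OC)C(O)(c2coc(-c3ccc(OCc4ccccc4)cc3)cc2=O)C1=O | intermediate
10 | (3Z)-4-{6-[4-(benzyloxy)phenyl]-4-oxo-4H-pyran-3-yl}-4-hydroxy-2,3-dimethoxybuta-1,3-dien-1-one (dienylketene) | COC(=C=O)/C(OC)=C(/O)c1coc(-c2ccc(OCc3ccccc3)cc2)cc1=O | intermediate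
11 | rac-2-[4-(benzyloxy)phenyl]-5-hydroxy-6,7-dimethoxy-4H-chromene-4,8(8aH)-dione (bicyclic dienone) | COC1=C(OC)C(=O)C2OC(-c3ccc(OCc4ccccc4)cc3)=CC(=O)C2=C1O | intermediate
12 | 2-[4-(benzyloxy)phenyl]-5,8-dihydroxy-6,7-dimethoxy-4H-chromen-4-one (hydroquinone) | COc1c(OC)c(O)c2c(=O)cc(-c3ccc(OCc4ccccc4)cc3)oc2c1O | intermediate
13 | 2-[4-(benzyloxy)phenyl]-5,6,7,8-tetramethoxy-4H-chromen-4-one | COc1c(OC)c(OC)c2c(=O)cc(-c3ccc(OCc4ccccc4)cc3)oc2c1OC | intermediate
14 | 4'-hydroxy-5,6,7,8-tetramethoxyflavone | COc1c(OC)c(OC)c2c(=O)cc(-c3ccc(O)cc3)oc2c1OC | target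

**Step count.** Total: 6 steps. Longest linear sequence: 6 steps (1 and 2 to 14).

**Steps most likely to fail**

1. Step 5 (key step). The ring may open with the hydroxyl rotating inward, so that the hydroxyl adds to the ketene and a butenolide forms instead of the A ring. The hydroquinone may autoxidise to the quinone before both hydroxyls are methylated, and methylation of the hydrogen-bonded 5-hydroxyl may stall. The fallback changes the substrate of the ring expansion and removes the hydroquinone stage. It sets out from 9, whose tertiary alcohol is methylated (MeI, Ag2O, K2CO3, MeCN, rt) to give rac-4-{6-[4-(benzyloxy)phenyl]-4-oxo-4H-pyran-3-yl}-2,3,4-trimethoxycyclobut-2-en-1-one F1. Heating F1 in toluene at 110 °C should lead through the methoxy dienylketene (3Z)-4-{6-[4-(benzyloxy)phenyl]-4-oxo-4H-pyran-3-yl}-2,3,4-trimethoxybuta-1,3-dien-1-one F2 and the dienone rac-2-[4-(benzyloxy)phenyl]-5,6,7-trimethoxy-4H-chromene-4,8(8aH)-dione F3 to the monophenol 2-[4-(benzyloxy)phenyl]-8-hydroxy-5,6,7-trimethoxy-4H-chromen-4-one F4. In this sequence no free hydroxyl is present during ring opening, no quinone can form, and only the unchelated 8-OH remains. Methylation of F4 (MeI, K2CO3, DMF, rt) comes back to the route at 13.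

2. Step 4. The isopropyl Grignard reagent may add to the pyranone in conjugate fashion instead of exchanging. The metallated pyranone may ring-open by β-elimination of the ring oxygen, or it may attack the squarate by addition–elimination instead of 1,2-addition. The fallback joins the two pieces through the other pyranone carbon by C–H metalation, without a halide or an exchange reagent. It sets out from 4, which DDQ (dioxane, 90 °C) dehydrogenates to 2-[4-(benzyloxy)phenyl]-4H-pyran-4-one F5. Deprotonation of its most acidic C6–H (the O–CH= position, as in the C2-metalation of chromones) with LiTMP in THF at –78 °C gives {6-[4-(benzyloxy)phenyl]-4-oxo-4H-pyran-2-yl}lithium F6, which has no β-leaving group. F6 is added at once to 7 to give the regioisomeric adduct rac-4-{6-[4-(benzyloxy)phenyl]-4-oxo-4H-pyran-2-yl}-4-hydroxy-2,3-dimethoxycyclobut-2-en-1-one F7. Heating F7 as in step 5 should lead through the dienylketene (3Z)-4-{6-[4-(benzyloxy)phenyl]-4-oxo-4H-pyran-2-yl}-4-hydroxy-2,3-dimethoxybuta-1,3-dien-1-one F8 and the dienone rac-2-[4-(benzyloxy)phenyl]-8-hydroxy-6,7-dimethoxy-4H-chromene-4,5(4aH)-dione F9 to the same hydroquinone 12; closure is now at the nucleophilic α-carbon of the pyranone (new bond C4a–C5). The fallback rejoins the route at 12, which is methylated in the same flask to 13.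

3. Step 3. DDQ may abstract hydride at the benzylic CH2 of the protecting group, which would cost the benzyl ether, or the dehydrogenation may be slow and incomplete. The fallback uses selenoxide elimination in place of hydride abstraction. It sets out from 5, which is deprotonated at C3 (LiHMDS, THF, –78 °C) to the enolate lithium 2-[4-(benzyloxy)phenyl]-5-iodo-2H-pyran-4-olate F10. Selenenylation with PhSeCl gives 2-[4-(benzyloxy)phenyl]-5-iodo-3-(phenylselanyl)-2,3-dihydro-4H-pyran-4-one F11, expected mainly as the trans isomer with selenium syn to C2–H. Oxidation (H2O2, CH2Cl2, 0 °C) gives the selenoxide 2-[4-(benzyloxy)phenyl]-5-iodo-3-(phenylseleninyl)-2,3-dihydro-4H-pyran-4-one F12, whose syn-elimination towards C2–H comes back to the route at 6.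

**Further compounds**

F1 | step 5 | rac-4-{6-[4-(benzyloxy)phenyl]-4-oxo-4H-pyran-3-yl}-2,3,4-trimethoxycyclobut-2-en-1-one | COC1=C(OC)C(OC)(c2coc(-c3ccc(OCc4ccccc4)cc3)cc2=O)C1=O
F2 | step 5 | (3Z)-4-{6-[4-(benzyloxy)phenyl]-4-oxo-4H-pyran-3-yl}-2,3,4-trimethoxybuta-1,3-dien-1-one | COC(=C=O)/C(OC)=C(/OC)c1coc(-c2ccc(OCc3ccccc3)cc2)cc1=O
F3 | step 5 | rac-2-[4-(benzyloxy)phenyl]-5,6,7-trimethoxy-4H-chromene-4,8(8aH)-dione | COC1=C(OC)C(=O)C2OC(-c3ccc(OCc4ccccc4)cc3)=CC(=O)C2=C1OC
F4 | step 5 | 2-[4-(benzyloxy)phenyl]-8-hydroxy-5,6,7-trimethoxy-4H-chromen-4-one | COc1c(OC)c(OC)c2c(=O)cc(-c3ccc(OCc4ccccc4)cc3)oc2c1O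
F5 | step 4 | 2-[4-(benzyloxy)phenyl]-4H-pyran-4-one | O=c1ccoc(-c2ccc(OCc3ccccc3)cc2)c1
F6 | step 4 | {6-[4-(benzyloxy)phenyl]-4-oxo-4H-pyran-2-yl}lithium | [Li]c1cc(=O)cc(-c2ccc(OCc3ccccc3)cc2)o1
F7 | step 4 | rac-4-{6-[4-(benzyloxy)phenyl]-4-oxo-4H-pyran-2-yl}-4-hydroxy-2,3-dimethoxycyclobut-2-en-1-one | COC1=C(OC)C(O)(c2cc(=O)cc(-c3ccc(OCc4ccccc4)cc3)o2)C1=O
F8 | step 4 | (3Z)-4-{6-[4-(benzyloxy)phenyl]-4-oxo-4H-pyran-2-yl}-4-hydroxy-2,3-dimethoxybuta-1,3-dien-1-one | COC(=C=O)/C(OC)=C(/O)c1cc(=O)cc(-c2ccc(OCc3ccccc3)cc2)o1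
F9 | step 4 | rac-2-[4-(benzyloxy)phenyl]-8-hydroxy-6,7-dimethoxy-4H-chromene-4,5(4aH)-dione | COC1=C(OC)C(O)=C2OC(-c3ccc(OCc4ccccc4)cc3)=CC(=O)C2C1=O
F10 | step 3 | lithium 2-[4-(benzyloxy)phenyl]-5-iodo-2H-pyran-4-olate (racemic) | [Li]OC1=CC(c2ccc(OCc3ccccc3)cc2)OC=C1I
F11 | step 3 | 2-[4-(benzyloxy)phenyl]-5-iodo-3-(phenylselanyl)-2,3-dihydro-4H-pyran-4-one (racemic, mainly trans) | O=C1C(I)=COC(c2ccc(OCc3ccccc3)cc2)C1[Se]c1ccccc1
F12 | step 3 | 2-[4-(benzyloxy)phenyl]-5-iodo-3-(phenylseleninyl)-2,3-dihydro-4H-pyran-4-one (racemic) | O=C1C(I)=COC(c2ccc(OCc3ccccc3)cc2)C1[Se](=O)c1ccccc1
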